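**Retrosynthetic overview**

- The target comes from a racemic benzhydrol (carbinol carbon C9) by ionic deoxygenation with loss of the MOM group, then fluoride desilylation.
- The benzhydrol comes from a one-flask aryne relay that forms C6'–CH2OMe and C1'–C9 from a 3-fluoro-5-methoxyphenyl silyl ether, methoxymethyllithium and an isocoumarin-5-carbaldehyde.
- Feature the strategy rests on: ring A carries CH2OMe on C6', the bridge carbon C9 on the adjacent C1', and OMe on C2' next to C1'. This is the pattern left when a nucleophile and then an electrophile add across a 3-methoxyaryne spanning C1'–C6'.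
- The aldehyde comes from phenol-directed formylation at C5 of 6-hydroxy-8-methoxy-3-methylisocoumarin, itself made by lateral acylation and enol lactonisation of a methyl orsellinate ether.
- Ring order: both benzene rings are bought; the pyranone ring of the isocoumarin is the only ring formed (step 5), before the fragments are joined.

Key step: step 8

Remark on the chemistry: the target has no stereocentre and is a single achiral compound. The only stereocentre met on the way (C9 of the benzhydrol) forms as the racemate and is removed in step 9. Ring A locants: C1' bears the bridge CH2 (C9), C2' OMe, C4' OH, C6' CH2OMe.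

**Route**

Step 1
Reactants: 1 3-fluoro-5-methoxyphenol
Product: 2 (3-fluoro-5-methoxyphenoxy)triisopropylsilane
Conditions: TIPSCl, imidazole, DMF, rt
Reagents that add atoms: chlorotriisopropylsilane, CC(C)[Si](Cl)(C(C)C)C(C)C
Why: Imidazole-promoted silylation of a phenol gives the aryl silyl ether; the aryl fluoride and methyl ether are inert.

Step 2
Reactants: 3 methyl 2,4-dihydroxy-6-methylbenzoate (methyl orsellinate)
Product: 4 methyl 2-hydroxy-4-(methoxymethoxy)-6-methylbenzoate
Conditions: MOMCl (1 equiv), i-Pr2NEt, CH2Cl2, 0 °C
Reagents that add atoms: chloromethyl methyl ether, COCCl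
Why: The 2-OH is hydrogen-bonded to the ester carbonyl and poorly nucleophilic, so Williamson-type O-alkylation with one equivalent of MOMCl should take the free 4-OH.

Step 3
Reactants: 4 methyl 2-hydroxy-4-(methoxymethoxy)-6-methylbenzoate
Product: 5 methyl 2-methoxy-4-(methoxymethoxy)-6-methylbenzoate
Conditions: MeI, K2CO3, DMF, 40 °C
Reagents that add atoms: iodomethane, CI
Why: Williamson methylation of the remaining chelated phenol under carbonate/DMF conditions; the MOM acetal and the hindered ester are stable to this base.

Step 4
Reactants: 5 methyl 2-methoxy-4-(methoxymethoxy)-6-methylbenzoate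
Product: 6 methyl 2-methoxy-4-(methoxymethoxy)-6-(2-oxopropyl)benzoate
Conditions: LDA, THF, −78 °C; then MeC(O)N(OMe)Me, −78 to −40 °C; sat. NH4Cl
Reagents that add atoms: N-methoxy-N-methylacetamide, CC(=O)N(C)OC
Why: Lateral lithiation of an ortho-toluate gives an ester-stabilised benzylic anion, and its acylation by a Weinreb amide should stop at the ketone because the tetrahedral chelate persists until work-up.

Step 5
Reactants: 6 methyl 2-methoxy-4-(methoxymethoxy)-6-(2-oxopropyl)benzoate
Product: 8 6-hydroxy-8-methoxy-3-methyl-1H-isochromen-1-one, via phenol keto ester 7 (not isolated)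
Conditions: HCl, MeOH, rt; evaporate; then TsOH·H2O (cat.), toluene, reflux with removal of MeOH
Reagents that add atoms: none
Why: Acid methanolysis removes the MOM acetal as volatile dimethoxymethane, and acid-catalysed enol lactonisation of the ortho-(2-oxopropyl)benzoate with loss of methanol then closes the pyranone ring by 6-exo-trig acyl substitution.

Step 6
Reactants: 8 6-hydroxy-8-methoxy-3-methyl-1H-isochromen-1-one
Product: 9 6-hydroxy-8-methoxy-3-methyl-1-oxo-1H-isochromene-5-carbaldehyde
Conditions: MgCl2, Et3N, (CH2O)n, MeCN, reflux; aq. HCl work-up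
Reagents that add atoms: paraformaldehyde (as formaldehyde), C=O
Why: Magnesium-mediated ortho-formylation of phenols (Casnati–Skattebøl) attacks only ortho to the phenoxide, and of the two ortho sites C5 should be preferred because it is para to the C8 methoxy group and is the 2-naphthol-type position next to the ring fusion, whereas C7 is wedged between two oxygen substituents.

Step 7
Reactants: 9 6-hydroxy-8-methoxy-3-methyl-1-oxo-1H-isochromene-5-carbaldehyde
Product: 10 8-methoxy-6-(methoxymethoxy)-3-methyl-1-oxo-1H-isochromene-5-carbaldehyde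
Conditions: MOMCl, i-Pr2NEt, CH2Cl2, 0 °C to rt
Reagents that add atoms: chloromethyl methyl ether, COCCl
Why: O-alkylation of the acidic salicylaldehyde-type phenol with MOMCl and Hünig's base; the MOM group is installed only now because it would not reliably survive steps 5 and 6.

Step 8
Reactants: 2 (3-fluoro-5-methoxyphenoxy)triisopropylsilane; 11 tributyl(methoxymethyl)stannane; 10 8-methoxy-6-(methoxymethoxy)-3-methyl-1-oxo-1H-isochromene-5-carbaldehyde
Product: 16 racemic 5-{hydroxy[2-methoxy-6-(methoxymethyl)-4-(triisopropylsilyloxy)phenyl]methyl}-8-methoxy-6-(methoxymethoxy)-3-methyl-1H-isochromen-1-one, via methoxymethyllithium 12 (not isolated), via fluoroaryllithium 13 (not isolated), via methoxyaryne 14 (not isolated), via aryllithium 15 (not isolated)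
Conditions: 2 (1.4 equiv), n-BuLi, THF, −78 °C; add 12 (1.55 equiv, from 11 and n-BuLi, THF, −78 °C, separate flask); −78 to −30 °C; recool to −78 °C, add 10 (1.0 equiv) in THF; sat. NH4Cl at −78 °C
Reagents that add atoms: none
Why: Proposed new method: n-BuLi removes the proton of 2 between F and OMe to give 13, which loses LiF on warming to the aryne 14; methoxymethyllithium 12, made apart by tin–lithium exchange of 11, adds to the aryne carbon C6' remote from the methoxy group, which puts the new carbanion on C1' where it is stabilised inductively by the C2' oxygen and chelated by both OMe and the new CH2OMe arm, and this aryllithium 15 then adds 1,2 to the aldehyde of 10 at −78 °C. The closest known reaction type is the carbolithiation of 3-methoxyarynes, generated from ortho-lithiated fluoroarenes, by alkyl- and aryllithiums with electrophilic trapping of the resulting 2-lithio-3-substituted anisole; what is new is an α-alkoxymethyllithium as the aryne nucleophile. No ring is closed, and the one new stereocentre (carbinol carbon C9) forms without control as the racemate, which does not matter because step 9 removes it. The step needs site-selective lithiation and regioselective aryne addition, secured by the C2' methoxy group together with the bulky silyl ether that shields both of its own ortho positions, and chemoselective attack on the aldehyde ahead of the lactone carbonyl, secured by the low temperature and the peri-methoxy shielding of C1. Only a small surplus of 12 over 2 is used, enough to keep the aryne from being intercepted by aryllithiums 13 and 15 but small enough that little of aldehyde 10 should be lost to direct methoxymethyl addition.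

Step 9
Reactants: 16 racemic 5-{hydroxy[2-methoxy-6-(methoxymethyl)-4-(triisopropylsilyloxy)phenyl]methyl}-8-methoxy-6-(methoxymethoxy)-3-methyl-1H-isochromen-1-one
Product: 17 6-hydroxy-8-methoxy-5-{[2-methoxy-6-(methoxymethyl)-4-(triisopropylsilyloxy)phenyl]methyl}-3-methyl-1H-isochromen-1-one
Conditions: Et3SiH (excess), TFA, CH2Cl2, 0 °C to rt
Reagents that add atoms: none
Why: Ionic hydrogenation: TFA ionises the doubly benzylic alcohol to a diarylmethyl cation stabilised by ortho and para oxygen on both rings and the silane delivers hydride, while the same medium cleaves the aryl MOM acetal and the silane reduces its methoxymethyl cation; the CH2OMe arm is meta to both ring-A oxygens and should not ionise, and the aryl TIPS ether tolerates TFA.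

Step 10
Reactants: 17 6-hydroxy-8-methoxy-5-{[2-methoxy-6-(methoxymethyl)-4-(triisopropylsilyloxy)phenyl]methyl}-3-methyl-1H-isochromen-1-one
Product: 18 6-hydroxy-5-{[4-hydroxy-2-methoxy-6-(methoxymethyl)phenyl]methyl}-8-methoxy-3-methyl-1H-isochromen-1-one (target)
Conditions: TBAF, AcOH, THF, 0 °C
Reagents that add atoms: none
Why: Fluoride-induced Si–O cleavage of the aryl silyl ether, buffered with acetic acid so that the lactone and the phenols are not exposed to strongly basic fluoride.

**Compound list**

1 | 3-fluoro-5-methoxyphenol | COc1cc(O)cc(F)c1 | starting material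
2 | (3-fluoro-5-methoxyphenoxy)triisopropylsilane | COc1cc(F)cc(O[Si](C(C)C)(C(C)C)C(C)C)c1 | intermediate
3 | methyl 2,4-dihydroxy-6-methylbenzoate (methyl orsellinate) | COC(=O)c1c(C)cc(O)cc1O | starting material
4 | methyl 2-hydroxy-4-(methoxymethoxy)-6-methylbenzoate | COC(=O)c1c(C)cc(OCOC)cc1O | intermediate
5 | methyl 2-methoxy-4-(methoxymethoxy)-6-methylbenzoate | COC(=O)c1c(C)cc(OCOC)cc1OC | intermediate
6 | methyl 2-methoxy-4-(methoxymethoxy)-6-(2-oxopropyl)benzoate | COC(=O)c1c(CC(C)=O)cc(OCOC)cc1OC | intermediate
7 | methyl 4-hydroxy-2-methoxy-6-(2-oxopropyl)benzoate (not isolated) | COC(=O)c1c(CC(C)=O)cc(O)cc1OC | intermediate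
8 | 6-hydroxy-8-methoxy-3-methyl-1H-isochromen-1-one | COc1cc(O)cc2cc(C)oc(=O)c12 | intermediate
9 | 6-hydroxy-8-methoxy-3-methyl-1-oxo-1H-isochromene-5-carbaldehyde | COc1cc(O)c(C=O)c2cc(C)oc(=O)c12 | intermediate
10 | 8-methoxy-6-(methoxymethoxy)-3-methyl-1-oxo-1H-isochromene-5-carbaldehyde | COCOc1cc(OC)c2c(=O)oc(C)cc2c1C=O | intermediate
11 | tributyl(methoxymethyl)stannane | CCCC[Sn](CCCC)(CCCC)COC | starting material
12 | (methoxymethyl)lithium (not isolated) | [Li]COC | intermediate
13 | [2-fluoro-6-methoxy-4-(triisopropylsilyloxy)phenyl]lithium (not isolated) | COc1cc(O[Si](C(C)C)(C(C)C)C(C)C)cc(F)c1[Li] | intermediate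
14 | 3-methoxy-5-(triisopropylsilyloxy)benzyne, aryne across C1'–C6' (not isolated) | COC1=CC(O[Si](C(C)C)(C(C)C)C(C)C)=CC#C1 | intermediate
15 | [2-methoxy-6-(methoxymethyl)-4-(triisopropylsilyloxy)phenyl]lithium (not isolated) | COCc1cc(O[Si](C(C)C)(C(C)C)C(C)C)cc(OC)c1[Li] | intermediate
16 | racemic 5-{hydroxy[2-methoxy-6-(methoxymethyl)-4-(triisopropylsilyloxy)phenyl]methyl}-8-methoxy-6-(methoxymethoxy)-3-methyl-1H-isochromen-1-one | COCc1cc(O[Si](C(C)C)(C(C)C)C(C)C)cc(OC)c1C(O)c1c(OCOC)cc(OC)c2c(=O)oc(C)cc12 | intermediate
17 | 6-hydroxy-8-methoxy-5-{[2-methoxy-6-(methoxymethyl)-4-(triisopropylsilyloxy)phenyl]methyl}-3-methyl-1H-isochromen-1-one | COCc1cc(O[Si](C(C)C)(C(C)C)C(C)C)cc(OC)c1Cc1c(O)cc(OC)c2c(=O)oc(C)cc12 | intermediate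
18 | 6-hydroxy-5-{[4-hydroxy-2-methoxy-6-(methoxymethyl)phenyl]methyl}-8-methoxy-3-methyl-1H-isochromen-1-one | COCc1cc(O)cc(OC)c1Cc1c(O)cc(OC)c2c(=O)oc(C)cc12 | target

**Step count**

Total steps: 10. Longest linear sequence: 9 steps (steps 2 to 10, from methyl orsellinate 3).

**Steps most likely to fail**

1. Step 8 (Proposed new method). Three processes could undermine it. Methoxymethyllithium may decompose in the temperature window in which LiF is lost. The aryne may be intercepted by the aryllithiums 13 or 15 instead of 12, giving biaryls. Surplus 12 may add directly to the aldehyde.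
Fallback, known chemistry: it sets out from aldehyde 10 and returns to the route at benzhydrol 16 by way of aryllithium 15, which is then made by directed ortho-metalation instead of the aryne relay. Commercial methyl 3-hydroxy-5-methoxybenzoate (COC(=O)c1cc(O)cc(OC)c1) is silylated with TIPSCl and imidazole to methyl 3-methoxy-5-(triisopropylsilyloxy)benzoate F1. DIBAL-H in CH2Cl2 at −78 °C should reduce this to [3-methoxy-5-(triisopropylsilyloxy)phenyl]methanol F2. NaH and MeI in THF at 0 °C should then give 1-methoxy-3-(methoxymethyl)-5-(triisopropylsilyloxy)benzene F3. n-BuLi in Et2O at 0 °C should lithiate F3 at the position flanked by OMe and CH2OMe, where the two directing groups cooperate and the silyl ether shields the other sites, to give 15. Addition of 10 at −78 °C would give 16.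

2. Step 6. The formylation may divide between C5 and C7, and the electron-poor phenol may react sluggishly.
Fallback: it sets out from benzoate 5 and returns at aldehyde 10, fixing the C5 substituent before the pyranone ring exists. NBS in MeCN at 0 °C should brominate 5 para to the methoxy group and next to the methyl group, not between the two oxygens, to give methyl 3-bromo-6-methoxy-4-(methoxymethoxy)-2-methylbenzoate F4. Lateral lithiation with LDA and acylation with N-methoxy-N-methylacetamide would give methyl 3-bromo-6-methoxy-4-(methoxymethoxy)-2-(2-oxopropyl)benzoate F5. HCl in MeOH would remove the MOM group to give methyl 3-bromo-4-hydroxy-6-methoxy-2-(2-oxopropyl)benzoate F6, not isolated, and TsOH in refluxing toluene would lactonise it to 5-bromo-6-hydroxy-8-methoxy-3-methyl-1H-isochromen-1-one F7. MOMCl and i-Pr2NEt would give 5-bromo-8-methoxy-6-(methoxymethoxy)-3-methyl-1H-isochromen-1-one F8. Stille coupling with tributyl(vinyl)stannane (Pd(PPh3)4, toluene, 100 °C) would give 5-ethenyl-8-methoxy-6-(methoxymethoxy)-3-methyl-1H-isochromen-1-one F9. Lemieux–Johnson cleavage (cat. OsO4, NaIO4, 2,6-lutidine, dioxane/water) of the terminal vinyl group, which should react ahead of the trisubstituted enol-lactone alkene, would give 10.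

3. Step 9. The diarylmethyl cation may be captured by the oxygen of the neighbouring CH2OMe arm; the cyclic oxonium could then lose its methyl group to give a 1-aryl-1,3-dihydroisobenzofuran, or the methyl ether could be lost in other ways, before hydride arrives.
Fallback: it sets out from benzhydrol 16 and returns at 17, removing the hydroxyl by a radical instead of a cation (Barton–McCombie deoxygenation). KHMDS, CS2 and then MeI in THF at −78 °C should give the xanthate O-{[2-methoxy-6-(methoxymethyl)-4-(triisopropylsilyloxy)phenyl][8-methoxy-6-(methoxymethoxy)-3-methyl-1-oxo-1H-isochromen-5-yl]methyl} S-methyl dithiocarbonate F10. Bu3SnH and AIBN in toluene at 90 °C should reduce it through the diarylmethyl radical to 8-methoxy-5-{[2-methoxy-6-(methoxymethyl)-4-(triisopropylsilyloxy)phenyl]methyl}-6-(methoxymethoxy)-3-methyl-1H-isochromen-1-one F11. HCl in MeOH at rt would remove the MOM group to give 17.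

**Further compounds**

F1 | step 8 | methyl 3-methoxy-5-(triisopropylsilyloxy)benzoate | COC(=O)c1cc(OC)cc(O[Si](C(C)C)(C(C)C)C(C)C)c1
F2 | step 8 | [3-methoxy-5-(triisopropylsilyloxy)phenyl]methanol | OCc1cc(OC)cc(O[Si](C(C)C)(C(C)C)C(C)C)c1
F3 | step 8 | 1-methoxy-3-(methoxymethyl)-5-(triisopropylsilyloxy)benzene | COCc1cc(OC)cc(O[Si](C(C)C)(C(C)C)C(C)C)c1
F4 | step 6 | methyl 3-bromo-6-methoxy-4-(methoxymethoxy)-2-methylbenzoate | COC(=O)c1c(C)c(Br)c(OCOC)cc1OC
F5 | step 6 | methyl 3-bromo-6-methoxy-4-(methoxymethoxy)-2-(2-oxopropyl)benzoate | COC(=O)c1c(CC(C)=O)c(Br)c(OCOC)cc1OC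
F6 | step 6 | methyl 3-bromo-4-hydroxy-6-methoxy-2-(2-oxopropyl)benzoate | COC(=O)c1c(CC(C)=O)c(Br)c(O)cc1OC
F7 | step 6 | 5-bromo-6-hydroxy-8-methoxy-3-methyl-1H-isochromen-1-one | COc1cc(O)c(Br)c2cc(C)oc(=O)c12
F8 | step 6 | 5-bromo-8-methoxy-6-(methoxymethoxy)-3-methyl-1H-isochromen-1-one | COCOc1cc(OC)c2c(=O)oc(C)cc2c1Br
F9 | step 6 | 5-ethenyl-8-methoxy-6-(methoxymethoxy)-3-methyl-1H-isochromen-1-one | COCOc1cc(OC)c2c(=O)oc(C)cc2c1C=C
F10 | step 9 | O-{[2-methoxy-6-(methoxymethyl)-4-(triisopropylsilyloxy)phenyl][8-methoxy-6-(methoxymethoxy)-3-methyl-1-oxo-1H-isochromen-5-yl]methyl} S-methyl dithiocarbonate | COCc1cc(O[Si](C(C)C)(C(C)C)C(C)C)cc(OC)c1C(OC(=S)SC)c1c(OCOC)cc(OC)c2c(=O)oc(C)cc12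
F11 | step 9 | 8-methoxy-5-{[2-methoxy-6-(methoxymethyl)-4-(triisopropylsilyloxy)phenyl]methyl}-6-(methoxymethoxy)-3-methyl-1H-isochromen-1-one | COCc1cc(O[Si](C(C)C)(C(C)C)C(C)C)cc(OC)c1Cc1c(OCOC)cc(OC)c2c(=O)oc(C)cc12
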